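**Retrosynthetic overview**
1. Locants (2,3-dihydro-1,4-benzodioxine): O1–C2(aryl)–C3(CH2OH)–O4–C4a–C5(OH)–C6–C7(styryl)–C8–C8a. Ring A is the benzo ring, ring B the dioxane ring, ring C the syringyl ring and ring D the resorcinol ring.
2. The E-alkene between C7 and ring D is cut by a Horner–Wadsworth–Emmons disconnection into a ring A C7 aldehyde and a ring D benzylphosphonate, with all phenols as silyl ethers.
3. Key disconnection: ring B, the only ring to be built, is taken apart at O4–C4a (the ring-closing aryl C–O bond) and at O1–C2 in the same operation. This leads back to 4-bromo-3,5-dihydroxybenzaldehyde and a doubly silylated (2S,3S)-epoxysinapyl alcohol.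
4. Enabling feature: C4a lies on the mirror axis C4a···C7 of ring A. It is flanked by the oxygens on C8a and C5, which are equivalent until one is alkylated (the other becomes C5–OH), and it is para to C7, where a formyl group activates C4a–Br. The 4-OH of ring C is para to C2, so strain release opens the oxirane to a p-quinone methide and keeps C2–O1 reversible, letting C3 alone dictate the trans ring.
5. The epoxide comes from syringaldehyde by Wittig olefination, reduction and Sharpless asymmetric epoxidation. Rings A, C and D are bought; ring B is formed in the key step.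

Key step: step 7

Remark on the chemistry: the (2S,3S) descriptors of the target correspond to the trans-2,3-disubstituted dioxane ring. The locants above are kept for all benzodioxine intermediates, whatever their principal group.

Step 1
Reactants: 1 syringaldehyde (4-hydroxy-3,5-dimethoxybenzaldehyde)
Product: 2 4-(tert-butyldimethylsilyloxy)-3,5-dimethoxybenzaldehyde
Conditions: TBSCl, imidazole, DMF, 23 °C
Reagents that add atoms: tert-butyldimethylsilyl chloride (TBSCl), CC(C)(C)[Si](C)(C)Cl
Why: Imidazole-promoted O-silylation of a phenol, which installs the fluoride-labile group that later triggers the key step.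

Step 2
Reactants: 2 4-(tert-butyldimethylsilyloxy)-3,5-dimethoxybenzaldehyde
Product: 3 ethyl (E)-3-[4-(tert-butyldimethylsilyloxy)-3,5-dimethoxyphenyl]prop-2-enoate
Conditions: Ph3P=CHCO2Et, toluene, 80 °C
Reagents that add atoms: ethyl (triphenylphosphoranylidene)acetate, CCOC(=O)C=P(c1ccccc1)(c1ccccc1)c1ccccc1
Why: Wittig olefination with a stabilised ylide runs under neutral conditions, should favour the E-enoate and spares the aryl silyl ether.

Step 3
Reactants: 3 ethyl (E)-3-[4-(tert-butyldimethylsilyloxy)-3,5-dimethoxyphenyl]prop-2-enoate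
Product: 4 (E)-3-[4-(tert-butyldimethylsilyloxy)-3,5-dimethoxyphenyl]prop-2-en-1-ol
Conditions: i-Bu2AlH (2.3 equiv), CH2Cl2, −78 °C; aq. potassium sodium tartrate
Reagents that add atoms: none
Why: 1,2-Reduction of an enoate to the allylic alcohol with i-Bu2AlH leaves the alkene geometry and the aryl silyl ether untouched.

Step 4
Reactants: 4 (E)-3-[4-(tert-butyldimethylsilyloxy)-3,5-dimethoxyphenyl]prop-2-en-1-ol
Product: 5 [(2S,3S)-3-[4-(tert-butyldimethylsilyloxy)-3,5-dimethoxyphenyl]oxiran-2-yl]methanol
Conditions: Ti(OiPr)4 (10 mol %), L-(+)-diisopropyl tartrate (12 mol %), t-BuOOH, 4 Å MS, CH2Cl2, −25 °C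
Reagents that add atoms: tert-butyl hydroperoxide, CC(C)(C)OO
Why: Sharpless asymmetric epoxidation with the L-(+)-tartrate delivers oxygen to the face of the E-allylic alcohol that gives the (2S,3S)-epoxide, which sets the carbon that becomes C3, while catalytic titanium and sieves limit opening of the electron-rich benzylic oxirane.

Step 5
Reactants: 5 [(2S,3S)-3-[4-(tert-butyldimethylsilyloxy)-3,5-dimethoxyphenyl]oxiran-2-yl]methanol
Product: 6 (2S,3S)-3-[4-(tert-butyldimethylsilyloxy)-3,5-dimethoxyphenyl]-2-[(triisopropylsilyloxy)methyl]oxirane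
Conditions: TIPSCl, imidazole, DMF, 0 to 23 °C
Reagents that add atoms: triisopropylsilyl chloride (TIPSCl), CC(C)[Si](Cl)(C(C)C)C(C)C
Why: O-Silylation of the primary alcohol with the most base-stable common silyl group blocks Payne rearrangement and ensures that only O4 is unmasked later.

Step 6
Reactants: 7 4-bromo-3,5-dimethoxybenzaldehyde
Product: 8 4-bromo-3,5-dihydroxybenzaldehyde
Conditions: BBr3 (3 equiv), CH2Cl2, −78 to 23 °C; H2O
Reagents that add atoms: none
Why: Lewis-acid cleavage of aryl methyl ethers with BBr3 frees both phenols, and the aryl bromide and (after aqueous work-up) the aldehyde are retained.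

Step 7
Reactants: 6 (2S,3S)-3-[4-(tert-butyldimethylsilyloxy)-3,5-dimethoxyphenyl]-2-[(triisopropylsilyloxy)methyl]oxirane; 8 4-bromo-3,5-dihydroxybenzaldehyde
Product: 11 (2S,3S)-5-hydroxy-2-(4-hydroxy-3,5-dimethoxyphenyl)-3-[(triisopropylsilyloxy)methyl]-2,3-dihydro-1,4-benzodioxine-7-carbaldehyde, via quinone methide 9 (not isolated), via threo benzyl aryl ether 10 (not isolated)
Conditions: 8 (1.3 equiv), CsF (1.1 equiv), Cs2CO3 (3 equiv), CuI (10 mol %), 3,4,7,8-tetramethyl-1,10-phenanthroline (20 mol %), 4 Å MS, DMF, Ar, 23 °C then 90 °C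
Reagents that add atoms: none
Why: Proposed new method: fluoride strips the phenolic TBS group of 6 and the ring C phenolate pushes open the strained oxirane at its benzylic C–O bond to give p-quinone methide 9, either of the two equivalent phenoxide oxygens of 8 adds to its exocyclic carbon (1,6-oxa-Michael addition, O1–C2) to give 10, and on warming monovalent copper binds the C3 alkoxide, inserts into the C4a–Br bond and reductively eliminates from trivalent copper to form O4–C4a. The closest known reaction types are the copper-catalysed tandem epoxide opening/intramolecular Ullmann etherification of 2-halophenols to 2,3-dihydro-1,4-benzodioxines, the fluoride-triggered release of quinone methides from O-silylated 4-hydroxybenzyl electrophiles and the addition of phenols to lignin-type quinone methides, and what is new is running them as one cascade that pairs a reversible C2–O1 bond with an irreversible O4–C4a coupling. Ring B, the only ring closed, forms in a six-membered exo mode by ipso substitution of bromide at the sp2 carbon C4a through a seven-membered cupracycle. C3 comes from the Sharpless epoxide and is retained because its C–O bond is never broken, whereas C2 is set under thermodynamic control by C3: while the ring C phenolate is free, the C2–O1 bond opens and recloses through the quinone methide before and after the coupling, the threo ether should cyclise faster (both substituents pseudo-equatorial) and any cis ring should drain into the diequatorial trans-(2S,3S) ring. Site selectivity is secured by the substrates: the quinone methide has one electrophilic carbon, the TIPS ether leaves O4 as the only alcohol, the mirror symmetry of 8 makes both first additions (and reclosure from either flanking oxygen) lead to the same product and leaves the second oxygen as C5–OH, and the formyl group para to C4a activates the bromide while damping C-alkylation of ring A. All oxygen additions to the quinone methide, double alkylation of 8 included, are reversible and only the C–O coupling is not, so the mixture should funnel to 11.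

Step 8
Reactants: 11 (2S,3S)-5-hydroxy-2-(4-hydroxy-3,5-dimethoxyphenyl)-3-[(triisopropylsilyloxy)methyl]-2,3-dihydro-1,4-benzodioxine-7-carbaldehyde
Product: 12 (2S,3S)-5-(tert-butyldimethylsilyloxy)-2-[4-(tert-butyldimethylsilyloxy)-3,5-dimethoxyphenyl]-3-[(triisopropylsilyloxy)methyl]-2,3-dihydro-1,4-benzodioxine-7-carbaldehyde
Conditions: TBSCl (3 equiv), imidazole, DMF, 23 °C
Reagents that add atoms: tert-butyldimethylsilyl chloride (TBSCl), CC(C)(C)[Si](C)(C)Cl
Why: O-Silylation of both phenols under weakly basic conditions caps the ring C oxygen, so the quinone methide channel is closed and C2 is locked for the basic olefination.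

Step 9
Reactants: 13 3,5-dihydroxybenzaldehyde
Product: 14 3,5-bis(tert-butyldimethylsilyloxy)benzaldehyde
Conditions: TBSCl (2.4 equiv), imidazole, DMF, 23 °C
Reagents that add atoms: tert-butyldimethylsilyl chloride (TBSCl), CC(C)(C)[Si](C)(C)Cl
Why: Standard O-silylation of phenols gives ring D the same fluoride-labile protection as the rest of the molecule.

Step 10
Reactants: 14 3,5-bis(tert-butyldimethylsilyloxy)benzaldehyde
Product: 15 [3,5-bis(tert-butyldimethylsilyloxy)phenyl]methanol
Conditions: NaBH4, MeOH/THF, 0 °C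
Reagents that add atoms: none
Why: Borohydride reduction of an aromatic aldehyde is fast at 0 °C and does not touch the aryl silyl ethers.

Step 11
Reactants: 15 [3,5-bis(tert-butyldimethylsilyloxy)phenyl]methanol
Product: 16 3,5-bis(tert-butyldimethylsilyloxy)benzyl bromide
Conditions: CBr4, PPh3, CH2Cl2, 0 °C
Reagents that add atoms: carbon tetrabromide, BrC(Br)(Br)Br
Why: The Appel reaction converts the benzylic alcohol into the bromide under essentially neutral conditions that silyl ethers tolerate.

Step 12
Reactants: 16 3,5-bis(tert-butyldimethylsilyloxy)benzyl bromide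
Product: 17 diethyl [3,5-bis(tert-butyldimethylsilyloxy)benzyl]phosphonate
Conditions: P(OEt)3, neat, 130 °C
Reagents that add atoms: triethyl phosphite, CCOP(OCC)OCC
Why: The Michaelis–Arbuzov reaction of a primary benzylic bromide with triethyl phosphite is driven by loss of the volatile alkyl bromide.

Step 13
Reactants: 12 (2S,3S)-5-(tert-butyldimethylsilyloxy)-2-[4-(tert-butyldimethylsilyloxy)-3,5-dimethoxyphenyl]-3-[(triisopropylsilyloxy)methyl]-2,3-dihydro-1,4-benzodioxine-7-carbaldehyde; 17 diethyl [3,5-bis(tert-butyldimethylsilyloxy)benzyl]phosphonate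
Product: 18 pentasilyl ether of the target: (2S,3S)-7-[(E)-2-[3,5-bis(tert-butyldimethylsilyloxy)phenyl]ethenyl]-5-(tert-butyldimethylsilyloxy)-2-[4-(tert-butyldimethylsilyloxy)-3,5-dimethoxyphenyl]-3-[(triisopropylsilyloxy)methyl]-2,3-dihydro-1,4-benzodioxine
Conditions: 17 (1.2 equiv), NaN(SiMe3)2 (1.2 equiv), THF, 0 °C; then 12, 0 to 23 °C
Reagents that add atoms: none
Why: Horner–Wadsworth–Emmons olefination of an aromatic aldehyde with a preformed benzylphosphonate anion should give the E-stilbene, and neither stereocentre is acidic or ionisable while ring C is silylated.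

Step 14
Reactants: 18 pentasilyl ether of the target
Product: 19 target, (2S,3S)-7-[(E)-2-(3,5-dihydroxyphenyl)ethenyl]-2-(4-hydroxy-3,5-dimethoxyphenyl)-3-(hydroxymethyl)-2,3-dihydro-1,4-benzodioxin-5-ol
Conditions: Bu4NF (6 equiv), AcOH (6 equiv), THF, 0 to 23 °C, Ar
Reagents that add atoms: none
Why: Fluoride-mediated global desilylation buffered with acetic acid removes four TBS groups and the TIPS group without building up phenolates, so the E-alkene, C2 and C3 stay as set.

**Compound list**
1 | syringaldehyde | COc1cc(C=O)cc(OC)c1O | starting material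
2 | 4-(tert-butyldimethylsilyloxy)-3,5-dimethoxybenzaldehyde | COc1cc(C=O)cc(OC)c1O[Si](C)(C)C(C)(C)C | intermediate
3 | ethyl (E)-3-[4-(tert-butyldimethylsilyloxy)-3,5-dimethoxyphenyl]prop-2-enoate | CCOC(=O)/C=C/c1cc(OC)c(O[Si](C)(C)C(C)(C)C)c(OC)c1 | intermediate
4 | (E)-3-[4-(tert-butyldimethylsilyloxy)-3,5-dimethoxyphenyl]prop-2-en-1-ol | OC/C=C/c1cc(OC)c(O[Si](C)(C)C(C)(C)C)c(OC)c1 | intermediate
5 | [(2S,3S)-3-[4-(tert-butyldimethylsilyloxy)-3,5-dimethoxyphenyl]oxiran-2-yl]methanol | OC[C@@H]1O[C@H]1c1cc(OC)c(O[Si](C)(C)C(C)(C)C)c(OC)c1 | intermediate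
6 | (2S,3S)-3-[4-(tert-butyldimethylsilyloxy)-3,5-dimethoxyphenyl]-2-[(triisopropylsilyloxy)methyl]oxirane | CC(C)[Si](C(C)C)(C(C)C)OC[C@@H]1O[C@H]1c1cc(OC)c(O[Si](C)(C)C(C)(C)C)c(OC)c1 | intermediate
7 | 4-bromo-3,5-dimethoxybenzaldehyde | COc1cc(C=O)cc(OC)c1Br | starting material
8 | 4-bromo-3,5-dihydroxybenzaldehyde | Oc1cc(C=O)cc(O)c1Br | intermediate
9 | 4-[(2R)-2-hydroxy-3-(triisopropylsilyloxy)propylidene]-2,6-dimethoxycyclohexa-2,5-dien-1-one (quinone methide) | CC(C)[Si](C(C)C)(C(C)C)OC[C@@H](C=C1C=C(OC)C(=O)C(OC)=C1)O | intermediate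
10 | 4-bromo-3-hydroxy-5-{[(1S,2S)-2-hydroxy-1-(4-hydroxy-3,5-dimethoxyphenyl)-3-(triisopropylsilyloxy)propyl]oxy}benzaldehyde (threo ether, in equilibrium with its benzylic epimer through 9) | COc1cc([C@H](Oc2cc(C=O)cc(O)c2Br)[C@@H](O)CO[Si](C(C)C)(C(C)C)C(C)C)cc(OC)c1O | intermediate
11 | (2S,3S)-5-hydroxy-2-(4-hydroxy-3,5-dimethoxyphenyl)-3-[(triisopropylsilyloxy)methyl]-2,3-dihydro-1,4-benzodioxine-7-carbaldehyde | COc1cc([C@@H]2Oc3cc(C=O)cc(O)c3O[C@H]2CO[Si](C(C)C)(C(C)C)C(C)C)cc(OC)c1O | intermediate
12 | bis-TBS ether of 11 | COc1cc([C@@H]2Oc3cc(C=O)cc(O[Si](C)(C)C(C)(C)C)c3O[C@H]2CO[Si](C(C)C)(C(C)C)C(C)C)cc(OC)c1O[Si](C)(C)C(C)(C)C | intermediate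
13 | 3,5-dihydroxybenzaldehyde | O=Cc1cc(O)cc(O)c1 | starting material
14 | 3,5-bis(tert-butyldimethylsilyloxy)benzaldehyde | O=Cc1cc(O[Si](C)(C)C(C)(C)C)cc(O[Si](C)(C)C(C)(C)C)c1 | intermediate
15 | [3,5-bis(tert-butyldimethylsilyloxy)phenyl]methanol | OCc1cc(O[Si](C)(C)C(C)(C)C)cc(O[Si](C)(C)C(C)(C)C)c1 | intermediate
16 | 3,5-bis(tert-butyldimethylsilyloxy)benzyl bromide | BrCc1cc(O[Si](C)(C)C(C)(C)C)cc(O[Si](C)(C)C(C)(C)C)c1 | intermediate
17 | diethyl [3,5-bis(tert-butyldimethylsilyloxy)benzyl]phosphonate | CCOP(=O)(OCC)Cc1cc(O[Si](C)(C)C(C)(C)C)cc(O[Si](C)(C)C(C)(C)C)c1 | intermediate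
18 | pentasilyl ether of the target | COc1cc([C@@H]2Oc3cc(/C=C/c4cc(O[Si](C)(C)C(C)(C)C)cc(O[Si](C)(C)C(C)(C)C)c4)cc(O[Si](C)(C)C(C)(C)C)c3O[C@H]2CO[Si](C(C)C)(C(C)C)C(C)C)cc(OC)c1O[Si](C)(C)C(C)(C)C | intermediate
19 | (2S,3S)-7-[(E)-2-(3,5-dihydroxyphenyl)ethenyl]-2-(4-hydroxy-3,5-dimethoxyphenyl)-3-(hydroxymethyl)-2,3-dihydro-1,4-benzodioxin-5-ol | COc1cc([C@@H]2Oc3cc(/C=C/c4cc(O)cc(O)c4)cc(O)c3O[C@H]2CO)cc(OC)c1O | target

Total step count: 14. Longest linear sequence: 9 (steps 1, 2, 3, 4, 5, 7, 8, 13, 14).

**Steps most likely to fail**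

Step 7. Several things could go wrong during the heating period.
- The quinone methide may tautomerise by loss of the C3 hydrogen faster than it is recaptured.
- Oxidative addition may be slow at a bromide flanked by two oxygens while free phenolates occupy copper.
- The silyl group may migrate from the primary oxygen to O4.
- The cis-to-trans equilibration may stay incomplete.

The fallback separates the events and uses only known reaction types. It sets out from 6 and 8.
- Only the first half is run (CsF, Cs2CO3, DMF, 0 to 23 °C, no copper), and 10 is isolated together with its benzylic epimer, the erythro ether F1.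
- The two are separated by chromatography, and F1 is re-equilibrated through 9 by renewed exposure to Cs2CO3 in DMF.
- Both phenols of 10 are silylated (TBSCl, imidazole, CH2Cl2, 0 °C; the hindered secondary alcohol stays free) to give the bis-TBS threo bromo alcohol F2. Its capped ring C oxygen makes C2 configurationally fixed.
- Palladium-catalysed intramolecular aryl etherification (Pd(OAc)2, 2-(di-tert-butylphosphino)-1,1'-binaphthyl, Cs2CO3, toluene, 70 °C, through zerovalent palladium) closes O4–C4a with retention. The route is rejoined at 12, so 11 and step 8 are bypassed.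

Step 4. The titanium alkoxide or the work-up may open the electron-rich benzylic oxirane, and the slow reaction at low temperature may erode enantioselectivity.

The fallback sets out from 4.
- Compound 4 is first silylated (TIPSCl, imidazole, DMF) to the allyl silyl ether F3.
- F3 is epoxidised by Shi epoxidation with the enantiomer of the fructose-derived ketone (prepared from L-sorbose), KHSO5, K2CO3 buffer, MeCN/dimethoxymethane/H2O, 0 °C.
- This is a Lewis-acid-free, basic medium, and its dioxirane should attack the face that gives the (2S,3S)-oxirane. The route is rejoined at 6, so 5 and step 5 are bypassed.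

Step 13. The basic phosphonate anion may remove phenolic silyl groups, which would reopen the quinone methide channel at C2, and E selectivity may be incomplete.

The fallback sets out from 12 and 14.
- Each aldehyde is methylenated (Ph3PCH3Br, NaN(SiMe3)2, THF, −78 to 0 °C) to give the ring A styrene F4 and 3,5-bis(tert-butyldimethylsilyloxy)styrene F5.
- The two styrenes are joined by base-free cross-metathesis (second-generation Grubbs catalyst, excess F5, CH2Cl2, 40 °C), which should give the E-stilbene.
- The route is rejoined at 18.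

**Further compounds**
F1 | step 7 | 4-bromo-3-hydroxy-5-{[(1R,2S)-2-hydroxy-1-(4-hydroxy-3,5-dimethoxyphenyl)-3-(triisopropylsilyloxy)propyl]oxy}benzaldehyde (erythro ether) | COc1cc([C@@H](Oc2cc(C=O)cc(O)c2Br)[C@@H](O)CO[Si](C(C)C)(C(C)C)C(C)C)cc(OC)c1O
F2 | step 7 | 4-bromo-3-(tert-butyldimethylsilyloxy)-5-{[(1S,2S)-1-[4-(tert-butyldimethylsilyloxy)-3,5-dimethoxyphenyl]-2-hydroxy-3-(triisopropylsilyloxy)propyl]oxy}benzaldehyde | COc1cc([C@H](Oc2cc(C=O)cc(O[Si](C)(C)C(C)(C)C)c2Br)[C@@H](O)CO[Si](C(C)C)(C(C)C)C(C)C)cc(OC)c1O[Si](C)(C)C(C)(C)C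
F3 | step 4 | (E)-1-[4-(tert-butyldimethylsilyloxy)-3,5-dimethoxyphenyl]-3-(triisopropylsilyloxy)prop-1-ene | CC(C)[Si](C(C)C)(C(C)C)OC/C=C/c1cc(OC)c(O[Si](C)(C)C(C)(C)C)c(OC)c1
F4 | step 13 | (2S,3S)-5-(tert-butyldimethylsilyloxy)-2-[4-(tert-butyldimethylsilyloxy)-3,5-dimethoxyphenyl]-7-ethenyl-3-[(triisopropylsilyloxy)methyl]-2,3-dihydro-1,4-benzodioxine | COc1cc([C@@H]2Oc3cc(C=C)cc(O[Si](C)(C)C(C)(C)C)c3O[C@H]2CO[Si](C(C)C)(C(C)C)C(C)C)cc(OC)c1O[Si](C)(C)C(C)(C)C
F5 | step 13 | 3,5-bis(tert-butyldimethylsilyloxy)styrene | C=Cc1cc(O[Si](C)(C)C(C)(C)C)cc(O[Si](C)(C)C(C)(C)C)c1
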